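## Analysis of the target

The target (24) is a stilbenolignan built on a 2,3-dihydro-1,4-benzodioxine. The benzo ring is ring B; the two sp3 carbons of the dioxane are Cα, carrying ring A (4-hydroxy-3,5-dimethoxyphenyl), and Cβ, carrying the hydroxymethyl carbon Cγ; Oa is the ring oxygen on Cα and Ob the ring oxygen on Cβ. Ring B also bears an (E)-2-(3,5-dihydroxyphenyl)ethenyl arm (ring C). Cα and Cβ are the only stereocentres; they are adjacent, both R, and ring A and Cγ are trans on the dioxane. The molecule has three phenols, a primary alcohol and an electron-rich E-stilbene that rules out late hydrogenation and strong acid; the ring A phenol is para to the benzylic Cα–Oa bond, so a phenoxide or an oxidant can expel Oa through a quinone methide and scramble Cα. The synthesis is hard on two counts: the absolute and relative configuration of two vicinal C–O centres, and the regiochemistry of ring B, where two similar oxygens must be told apart (Oa on the ring carbon meta to the styryl-bearing carbon, Ob on the ring carbon para to it). The strategy rests on this pattern of ring B: the Oa carbon and the Ob carbon are neighbours, with the carbon substituent para to the Ob carbon and meta to the Oa carbon. That is the arrangement expected when a polarised ketene acetal (acetal carbon on Ob, nucleophilic CH carbon on Oa) adds across C3 and C6 of 5-carbomethoxy-2-pyrone and the adduct aromatises. Ring B can therefore be grown onto a finished, stereodefined dioxane instead of being bought as a catechol.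

## Retrosynthetic reasoning

**Silyl ethers and the stilbene.** The four silyl ethers of 23 are removed last, so that free phenols appear only in the final step. The stilbene C=C is then cut by a Horner–Wadsworth–Emmons disconnection into aldehyde 18 and phosphonate 22. This is the only C–C bond joining two fragments of comparable size, its formation is reliably E-selective, and the hydrogenation-sensitive alkene then exists for two steps only. Phosphonate 22 goes back through bromide 21 and tris-silyl ether 20 to 3,5-dihydroxybenzyl alcohol 19.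

**Oxidation level and protecting group on ring A.** Aldehyde 18 is traced through benzylic alcohol 17 to methyl ester 16. The ring A silyl ether of 16 comes from phenol 15, and 15 from benzyl ether 14 by hydrogenolysis. The benzyl group is kept through the front half because it survives hydride, titanium alkoxide, hydroxide and silyl triflate. It has to go before the stilbene exists, and the freed phenol is silylated at once so that no phenoxide para to the Cα–Oa bond is present in the oxidation and the basic olefination.

**Ring B (key disconnection).** In 14 the two ring B bonds C4a–C5 and C8a–C8 are cut, which removes four carbons of ring B and the ester as methyl coumalate 11 and leaves the dioxane as O-silyl ketene acetal 10. Cutting here uses the fact that Oa and Ob sit on neighbouring carbons with the ester para to the Ob carbon. It avoids any differentiation of two phenolic oxygens, because in 10 one oxygen is an acyl oxygen and the other an alkyl oxygen. The forward reaction has to form two C–C bonds with one regiochemistry, then decarboxylate and lose the silyloxy group, while leaving Cα and Cβ untouched.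

**Ketene acetal.** 10 is the enol silyl ether of trans lactone 9. This step only has to enolise a lactone whose α-carbon carries Oa without disturbing the benzylic ether next to it.

**Ob–Cβ bond.** Lactone 9 is opened at the Ob–Cβ bond to hydroxy acid 8. Closing this bond by a Mitsunobu reaction inverts Cβ, which is what converts the erythro chain that epoxide opening delivers into the trans ring. Acid 8 comes from ester 7, and 7 from diol 6 by silylation of the primary Cγ hydroxyl, which must be blocked so that only the Cβ hydroxyl can cyclise.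

**Oa–Cα bond.** Diol 6 is cut at the Oa–Cα bond into epoxy alcohol 4 and glycolate ester 5. The benzylic carbon of 4 is the natural electrophile, a titanium chelate directs attack to it, and the opening inverts Cα. The glycolate brings in Oa, the future nucleophilic CH carbon and the future acetal carbon in one piece.

**Source of chirality.** Epoxy alcohol 4 comes from allylic alcohol 3 by Sharpless epoxidation, the single enantioselective step; both stereocentres of 24 follow from it by two SN2 inversions. Alcohol 3 is the reduction product of ester 2, made by double benzylation of sinapic acid 1.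

## Alternatives that were turned down

**Alternative 1: oxidative closure through a quinone methide.**
- Disconnection: the Oa–Cα bond, with Ob–Cβ and the Cβ stereocentre already present in an open-chain aryl ether taken from a three-carbon chiral-pool unit.
- Forward key step: Ag2O oxidises the 4-alkyl-2,6-dimethoxyphenol of ring A to its para-quinone methide, and the free ring B hydroxyl adds to Cα. This closes the dioxane and gives (2R,3R)-3-(4-hydroxy-3,5-dimethoxyphenyl)-2-(hydroxymethyl)-2,3-dihydro-1,4-benzodioxine-6-carbaldehyde A1.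
- For: the route is very short and needs no protecting group on ring A. Ring B regiochemistry is settled by a simple etherification of the more acidic hydroxyl para to the formyl group. A1 is two operations from the target.
- Against: Cα is formed by addition to a planar quinone methide, so its configuration depends only on 1,2-induction from Cβ and on the trans preference of the ring. The quinone methide of a saturated 4-alkylphenol forms less readily than that of a propenylphenol and can tautomerise or oligomerise. A free aldehyde and an electron-rich phenol are exposed to the oxidant.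
- Comparison: on step economy this alternative is clearly stronger, and on ring B regiochemistry it is equally secure. The chosen route offers instead Cα and Cβ both fixed by reagent control and stereospecific SN2 steps before ring B exists.

**Alternative 2: Sharpless epoxide relayed through a 6-exo epoxide opening.**
- Disconnection: the Ob–Cβ bond.
- Forward key step: K2CO3 ionises the ring B hydroxyl para to the formyl group. The phenoxide attacks Cβ of a terminal Cβ–Cγ epoxide in a 6-exo mode with inversion, closing the dioxane and freeing the Cγ hydroxyl. The product is (2R,3R)-3-[4-(benzyloxy)-3,5-dimethoxyphenyl]-2-(hydroxymethyl)-2,3-dihydro-1,4-benzodioxine-6-carbaldehyde A2.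
- For: both stereocentres come from one asymmetric epoxidation through stereospecific steps. The ring closure is a well-behaved intramolecular epoxide opening. A2 already has the free Cγ hydroxyl and the formyl group for olefination.
- Against: the Oa–Cα bond must first be made by benzylic opening with a ring B phenol whose second hydroxyl has to be masked and unmasked. The resulting diol must be turned into the terminal epoxide. Attack at Cγ (7-endo) competes. Removal of the benzyl group has to be fitted around an aldehyde and then a stilbene.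
- Comparison: in reliability this is the strongest of the four, and it is at least as short as the chosen route. The chosen route offers a ring B regiochemistry that does not depend on telling two phenolic hydroxyls apart with protecting groups, and a late, convergent construction of the arene from a cheap pyrone.

**Alternative 3: SNAr closure on a fluoride para to the formyl group.**
- Disconnection: the C(aryl)–Ob bond.
- Forward key step: K2CO3 in DMF turns the Cβ hydroxyl into an alkoxide that displaces fluoride para to the formyl group through a Meisenheimer intermediate and closes the dioxane. The free ring A phenoxide lets the Cα–Oa bond open reversibly to a quinone methide, so Cα equilibrates to trans. The product is (2R,3R)-2-[(benzyloxy)methyl]-3-(4-hydroxy-3,5-dimethoxyphenyl)-2,3-dihydro-1,4-benzodioxine-6-carbaldehyde A3.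
- For: regiochemistry is fixed by the position of the fluoride. The formyl group both activates the substitution and serves as the olefination handle. Only Cβ has to be made by asymmetric synthesis.
- Against: Cα is set under thermodynamic control, and the equilibrium need not be one-sided. The quinone methide can be intercepted intermolecularly. The benzyl ether on Cγ of A3 must be removed in the presence of an aldehyde or, later, of the stilbene.
- Comparison: length is comparable, and the regiochemical certainty is higher than that of an untested cycloaddition. The chosen strategy sets Cα kinetically by SN2 inversion and does not rely on equilibration.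

Key step: step 9

Remark on the chemistry (assumption): the glycolate unit is introduced as its isopropyl ester 5, a catalogue compound, because a methyl ester would exchange with the isopropoxide ligands of Ti(OiPr)4; the ester is hydrolysed two steps later, so nothing else changes.

## Route

Step 1
Reactants: 1 sinapic acid, (E)-3-(4-hydroxy-3,5-dimethoxyphenyl)prop-2-enoic acid
Product: 2 benzyl (E)-3-[4-(benzyloxy)-3,5-dimethoxyphenyl]prop-2-enoate
Conditions: BnBr (2.5 equiv), K2CO3, DMF, 60 °C
Reagents that add atoms: benzyl bromide, BrCc1ccccc1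
Why: Williamson etherification of the phenoxide and alkylation of the carboxylate in one operation protect ring A and give an ester ready for reduction.

Step 2
Reactants: 2 benzyl (E)-3-[4-(benzyloxy)-3,5-dimethoxyphenyl]prop-2-enoate
Product: 3 (E)-3-[4-(benzyloxy)-3,5-dimethoxyphenyl]prop-2-en-1-ol
Conditions: i-Bu2AlH (3 equiv), CH2Cl2, −78 → 0 °C; aq. potassium sodium tartrate
Reagents that add atoms: none
Why: 1,2-Reduction of an α,β-unsaturated ester by an aluminium hydride gives the allylic alcohol and leaves the E-alkene and the benzyl ether intact.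

Step 3
Reactants: 3 (E)-3-[4-(benzyloxy)-3,5-dimethoxyphenyl]prop-2-en-1-ol
Product: 4 [(2S,3S)-3-[4-(benzyloxy)-3,5-dimethoxyphenyl]oxiran-2-yl]methanol
Conditions: Ti(OiPr)4 (10 mol %), L-(+)-diisopropyl tartrate (12 mol %), t-BuOOH, 4 Å MS, CH2Cl2, −20 °C
Reagents that add atoms: tert-butyl hydroperoxide, CC(C)(C)OO
Why: Sharpless asymmetric epoxidation; with the L-(+)-tartrate the oxygen is delivered to the face of the E-allylic alcohol that gives the (2S,3S)-epoxide, which fixes the absolute configuration of both future stereocentres. The two meta methoxy groups are inductively withdrawing at the benzylic carbon and twist the 4-benzyloxy group out of conjugation, so the epoxide should be far less labile than a 4-alkoxyphenyl epoxide.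

Step 4
Reactants: 4 [(2S,3S)-3-[4-(benzyloxy)-3,5-dimethoxyphenyl]oxiran-2-yl]methanol; 5 propan-2-yl 2-hydroxyacetate (isopropyl glycolate)
Product: 6 propan-2-yl 2-{[(1R,2S)-1-[4-(benzyloxy)-3,5-dimethoxyphenyl]-2,3-dihydroxypropyl]oxy}acetate
Conditions: Ti(OiPr)4 (1.5 equiv) premixed with 5 (8 equiv), i-PrOH removed in vacuo; then 4, CH2Cl2, rt
Reagents that add atoms: none
Why: Titanium-mediated opening of a 2,3-epoxy alcohol: the epoxy alkoxide binds titanium and the glycolate hydroxyl attacks C3, which is also the benzylic carbon, with inversion. This forms the Oa–Cα bond and sets Cα as R while Cβ stays S.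

Step 5
Reactants: 6 propan-2-yl 2-{[(1R,2S)-1-[4-(benzyloxy)-3,5-dimethoxyphenyl]-2,3-dihydroxypropyl]oxy}acetate
Product: 7 propan-2-yl 2-{[(1R,2S)-1-[4-(benzyloxy)-3,5-dimethoxyphenyl]-3-[(tert-butyldimethylsilyl)oxy]-2-hydroxypropyl]oxy}acetate
Conditions: TBSCl (1.05 equiv), imidazole, CH2Cl2, 0 °C
Reagents that add atoms: tert-butyldimethylsilyl chloride, CC(C)(C)[Si](C)(C)Cl
Why: Silylation selects the primary Cγ hydroxyl over the hindered secondary Cβ hydroxyl on steric grounds, so only the Cβ hydroxyl remains for the ring closure.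

Step 6
Reactants: 7 propan-2-yl 2-{[(1R,2S)-1-[4-(benzyloxy)-3,5-dimethoxyphenyl]-3-[(tert-butyldimethylsilyl)oxy]-2-hydroxypropyl]oxy}acetate
Product: 8 2-{[(1R,2S)-1-[4-(benzyloxy)-3,5-dimethoxyphenyl]-3-[(tert-butyldimethylsilyl)oxy]-2-hydroxypropyl]oxy}acetic acid
Conditions: LiOH (2 equiv), THF/H2O, 0 °C → rt; then dil. HCl to pH 4, 0 °C
Reagents that add atoms: lithium hydroxide, [Li+].[OH-]
Why: Saponification of an α-alkoxy ester is fast under mild conditions that leave the primary silyl ether and the benzyl ether untouched.

Step 7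
Reactants: 8 2-{[(1R,2S)-1-[4-(benzyloxy)-3,5-dimethoxyphenyl]-3-[(tert-butyldimethylsilyl)oxy]-2-hydroxypropyl]oxy}acetic acid
Product: 9 (5R,6R)-5-[4-(benzyloxy)-3,5-dimethoxyphenyl]-6-{[(tert-butyldimethylsilyl)oxy]methyl}-1,4-dioxan-2-one
Conditions: PPh3, DIAD, THF (0.01 M), slow addition of 8, 0 °C → rt
Reagents that add atoms: none
Why: Mitsunobu lactonisation: the Cβ hydroxyl is activated as its oxyphosphonium ion and displaced by the tethered carboxylate in a 6-exo-tet SN2 step. This forms the Ob–Cβ bond with inversion (S to R) and so gives the trans lactone; high dilution suppresses oligomers.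

Step 8
Reactants: 9 (5R,6R)-5-[4-(benzyloxy)-3,5-dimethoxyphenyl]-6-{[(tert-butyldimethylsilyl)oxy]methyl}-1,4-dioxan-2-one
Product: 10 tert-butyl({(5R,6R)-5-[4-(benzyloxy)-3,5-dimethoxyphenyl]-6-{[(tert-butyldimethylsilyl)oxy]methyl}-5,6-dihydro-1,4-dioxin-2-yl}oxy)dimethylsilane
Conditions: TBSOTf (1.3 equiv), Et3N (2 equiv), CH2Cl2, −78 → 0 °C; pentane, filtration, used crude
Reagents that add atoms: tert-butyldimethylsilyl trifluoromethanesulfonate, CC(C)(C)[Si](C)(C)OS(=O)(=O)C(F)(F)F
Why: Soft enolisation: silylation of the lactone carbonyl oxygen acidifies the α-CH2, which the amine deprotonates to give the O-silyl ketene acetal. Avoiding a lithium enolate excludes Wittig rearrangement of the benzylic ether, and the ring fixes the alkene geometry while Cα and Cβ are not involved.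

Step 9
Reactants: 10 tert-butyl({(5R,6R)-5-[4-(benzyloxy)-3,5-dimethoxyphenyl]-6-{[(tert-butyldimethylsilyl)oxy]methyl}-5,6-dihydro-1,4-dioxin-2-yl}oxy)dimethylsilane; 11 methyl coumalate (methyl 2-oxo-2H-pyran-5-carboxylate)
Product: 14 methyl (2R,3R)-3-[4-(benzyloxy)-3,5-dimethoxyphenyl]-2-{[(tert-butyldimethylsilyl)oxy]methyl}-2,3-dihydro-1,4-benzodioxine-6-carboxylate, via bridged lactone cycloadduct 12 (not isolated), via silyloxy cyclohexadiene 13 (not isolated)
Conditions: 11 (1.5 equiv), PhMe, 80 → 110 °C; then DBU (cat.), rt
Reagents that add atoms: none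
Why: Proposed new method: the closest known reaction type is the inverse-electron-demand Diels–Alder reaction of methyl coumalate and related 2-pyrones with acyclic ketene acetals and enol ethers, which gives benzoates after loss of CO2 and an alcohol; new here is a lactone-derived cyclic O-silyl ketene acetal whose two ring oxygens are kept, so that the arene is annulated onto a dioxane. The HOMO of 10 is largest on its CH carbon (one oxygen against two on the acetal carbon) and the LUMO of 11 is largest on C6, the terminus conjugated to both the ester and the lactone carbonyl, so the CH carbon (bearing Oa) should bond to C6 and the acetal carbon (bearing Ob and the silyloxy group) to C3 in a concerted but asynchronous [4+2] addition, giving bridged lactone 12. Retro-[4+2] extrusion of CO2 from 12 gives cyclohexadiene 13, and 1,2-elimination of t-BuMe2SiOH across the former ketene acetal carbons aromatises it to 14. Ring B is thus closed by an intermolecular [4+2] annulation in which both new C–C bonds are made to the existing C=C of the dihydrodioxine, four ring atoms coming from the pyrone and two from the ketene acetal. No lasting stereocentre is created: the sp3 centres of 12 and 13 vanish on aromatisation, and Cα and Cβ lie outside the reacting π system and are carried through unchanged. Two selectivities are required. The regiochemistry follows from the matched polarisation just described and places the ester para to the Ob carbon and meta to the Oa carbon. The leaving group in 13 should be the silanolate, the better nucleofuge, in an E1cB-type elimination through the vinylogous ester enolate (the ring-fusion C–H is γ to the ester), which is why the medium is kept neutral to basic: acid would protonate the more basic ring oxygen Ob and open the dioxane.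

Step 10
Reactants: 14 methyl (2R,3R)-3-[4-(benzyloxy)-3,5-dimethoxyphenyl]-2-{[(tert-butyldimethylsilyl)oxy]methyl}-2,3-dihydro-1,4-benzodioxine-6-carboxylate
Product: 15 methyl (2R,3R)-2-{[(tert-butyldimethylsilyl)oxy]methyl}-3-(4-hydroxy-3,5-dimethoxyphenyl)-2,3-dihydro-1,4-benzodioxine-6-carboxylate
Conditions: H2 (1 atm), 10% Pd/C, EtOAc, rt
Reagents that add atoms: none
Why: Hydrogenolysis of the primary aryl benzyl ether should be much faster than cleavage of the hindered, secondary benzylic Cα–Oa bond. It is done here because the stilbene made later would not survive hydrogen, and ethyl acetate as solvent spares the silyl ether.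

Step 11
Reactants: 15 methyl (2R,3R)-2-{[(tert-butyldimethylsilyl)oxy]methyl}-3-(4-hydroxy-3,5-dimethoxyphenyl)-2,3-dihydro-1,4-benzodioxine-6-carboxylate
Product: 16 methyl (2R,3R)-3-{4-[(tert-butyldimethylsilyl)oxy]-3,5-dimethoxyphenyl}-2-{[(tert-butyldimethylsilyl)oxy]methyl}-2,3-dihydro-1,4-benzodioxine-6-carboxylate
Conditions: TBSCl, imidazole, DMAP (cat.), DMF, rt
Reagents that add atoms: tert-butyldimethylsilyl chloride, CC(C)(C)[Si](C)(C)Cl
Why: Silylation masks the ring A phenol so that no phenoxide para to the Cα–Oa bond and no oxidisable phenol is present during oxidation and olefination. The group leaves with the other silyl ethers in the last step.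

Step 12
Reactants: 16 methyl (2R,3R)-3-{4-[(tert-butyldimethylsilyl)oxy]-3,5-dimethoxyphenyl}-2-{[(tert-butyldimethylsilyl)oxy]methyl}-2,3-dihydro-1,4-benzodioxine-6-carboxylate
Product: 17 [(2R,3R)-3-{4-[(tert-butyldimethylsilyl)oxy]-3,5-dimethoxyphenyl}-2-{[(tert-butyldimethylsilyl)oxy]methyl}-2,3-dihydro-1,4-benzodioxin-6-yl]methanol
Conditions: i-Bu2AlH (2.5 equiv), CH2Cl2, −78 → 0 °C; aq. potassium sodium tartrate
Reagents that add atoms: none
Why: Hydride reduction of the aryl ester to the benzylic alcohol; aryl and alkyl silyl ethers are inert to the reagent.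

Step 13
Reactants: 17 [(2R,3R)-3-{4-[(tert-butyldimethylsilyl)oxy]-3,5-dimethoxyphenyl}-2-{[(tert-butyldimethylsilyl)oxy]methyl}-2,3-dihydro-1,4-benzodioxin-6-yl]methanol
Product: 18 (2R,3R)-3-{4-[(tert-butyldimethylsilyl)oxy]-3,5-dimethoxyphenyl}-2-{[(tert-butyldimethylsilyl)oxy]methyl}-2,3-dihydro-1,4-benzodioxine-6-carbaldehyde
Conditions: MnO2 (activated, excess), CH2Cl2, rt
Reagents that add atoms: none
Why: MnO2 oxidises benzylic alcohols selectively to aldehydes without over-oxidation, and with the phenol silylated no quinone methide can form.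

Step 14
Reactants: 19 3,5-dihydroxybenzyl alcohol
Product: 20 tert-butyl({3,5-bis[(tert-butyldimethylsilyl)oxy]phenyl}methoxy)dimethylsilane
Conditions: TBSCl (3.5 equiv), imidazole, DMF, rt
Reagents that add atoms: tert-butyldimethylsilyl chloride, CC(C)(C)[Si](C)(C)Cl
Why: Exhaustive silylation of the two phenols and the benzylic alcohol avoids any need to tell them apart at this stage.

Step 15
Reactants: 20 tert-butyl({3,5-bis[(tert-butyldimethylsilyl)oxy]phenyl}methoxy)dimethylsilane
Product: 21 {[5-(bromomethyl)-1,3-phenylene]bis(oxy)}bis(tert-butyldimethylsilane), 3,5-bis[(tert-butyldimethylsilyl)oxy]benzyl bromide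
Conditions: Ph3PBr2 (1.2 equiv), CH2Cl2, 0 °C → rt
Reagents that add atoms: dibromotriphenylphosphorane, BrP(Br)(c1ccccc1)(c1ccccc1)c1ccccc1
Why: Triphenylphosphine dibromide converts alkyl silyl ethers directly into bromides: the ether oxygen attacks phosphorus, the silyl group leaves as silyl bromide and bromide displaces Ph3PO at the benzylic carbon. Aryl silyl ethers cannot undergo the SN2 step and stay.

Step 16
Reactants: 21 3,5-bis[(tert-butyldimethylsilyl)oxy]benzyl bromide
Product: 22 diethyl ({3,5-bis[(tert-butyldimethylsilyl)oxy]phenyl}methyl)phosphonate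
Conditions: P(OEt)3 (neat), 130 °C
Reagents that add atoms: triethyl phosphite, CCOP(OCC)OCC
Why: Michaelis–Arbuzov reaction of a benzylic bromide; the aryl silyl ethers tolerate the neutral thermal conditions.

Step 17
Reactants: 18 (2R,3R)-3-{4-[(tert-butyldimethylsilyl)oxy]-3,5-dimethoxyphenyl}-2-{[(tert-butyldimethylsilyl)oxy]methyl}-2,3-dihydro-1,4-benzodioxine-6-carbaldehyde; 22 diethyl ({3,5-bis[(tert-butyldimethylsilyl)oxy]phenyl}methyl)phosphonate
Product: 23 (2R,3R)-6-[(E)-2-{3,5-bis[(tert-butyldimethylsilyl)oxy]phenyl}ethenyl]-3-{4-[(tert-butyldimethylsilyl)oxy]-3,5-dimethoxyphenyl}-2-{[(tert-butyldimethylsilyl)oxy]methyl}-2,3-dihydro-1,4-benzodioxine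
Conditions: NaH, THF, 0 °C → rt
Reagents that add atoms: none
Why: Horner–Wadsworth–Emmons olefination of an aryl aldehyde with a benzylphosphonate anion; reversible addition and elimination through the less crowded oxaphosphetane should give the E-stilbene.

Step 18
Reactants: 23 (2R,3R)-6-[(E)-2-{3,5-bis[(tert-butyldimethylsilyl)oxy]phenyl}ethenyl]-3-{4-[(tert-butyldimethylsilyl)oxy]-3,5-dimethoxyphenyl}-2-{[(tert-butyldimethylsilyl)oxy]methyl}-2,3-dihydro-1,4-benzodioxine
Product: 24 5-[(E)-2-[(2R,3R)-3-(4-hydroxy-3,5-dimethoxyphenyl)-2-(hydroxymethyl)-2,3-dihydro-1,4-benzodioxin-6-yl]ethenyl]benzene-1,3-diol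
Conditions: Bu4NF/AcOH (1:1, 6 equiv), THF, 0 °C → rt
Reagents that add atoms: none
Why: Fluoride cleaves the three aryl silyl ethers and the alkyl silyl ether in one operation. Acetic acid keeps the freed ring A phenol protonated, so the Cα–Oa bond is not opened through a quinone methide and Cα keeps its configuration.

## Compound list

1 | sinapic acid, (E)-3-(4-hydroxy-3,5-dimethoxyphenyl)prop-2-enoic acid | COc1cc(/C=C/C(=O)O)cc(OC)c1O | starting material
2 | benzyl (E)-3-[4-(benzyloxy)-3,5-dimethoxyphenyl]prop-2-enoate | COc1cc(/C=C/C(=O)OCc2ccccc2)cc(OC)c1OCc1ccccc1 | intermediate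
3 | (E)-3-[4-(benzyloxy)-3,5-dimethoxyphenyl]prop-2-en-1-ol | COc1cc(/C=C/CO)cc(OC)c1OCc1ccccc1 | intermediate
4 | [(2S,3S)-3-[4-(benzyloxy)-3,5-dimethoxyphenyl]oxiran-2-yl]methanol | OC[C@@H]1O[C@H]1c1cc(OC)c(OCc2ccccc2)c(OC)c1 | intermediate
5 | propan-2-yl 2-hydroxyacetate (isopropyl glycolate) | CC(C)OC(=O)CO | starting material
6 | propan-2-yl 2-{[(1R,2S)-1-[4-(benzyloxy)-3,5-dimethoxyphenyl]-2,3-dihydroxypropyl]oxy}acetate | CC(C)OC(=O)CO[C@H](c1cc(OC)c(OCc2ccccc2)c(OC)c1)[C@H](CO)O | intermediate
7 | propan-2-yl 2-{[(1R,2S)-1-[4-(benzyloxy)-3,5-dimethoxyphenyl]-3-[(tert-butyldimethylsilyl)oxy]-2-hydroxypropyl]oxy}acetate | CC(C)OC(=O)CO[C@H](c1cc(OC)c(OCc2ccccc2)c(OC)c1)[C@H](CO[Si](C)(C)C(C)(C)C)O | intermediate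
8 | 2-{[(1R,2S)-1-[4-(benzyloxy)-3,5-dimethoxyphenyl]-3-[(tert-butyldimethylsilyl)oxy]-2-hydroxypropyl]oxy}acetic acid | OC(=O)CO[C@H](c1cc(OC)c(OCc2ccccc2)c(OC)c1)[C@H](CO[Si](C)(C)C(C)(C)C)O | intermediate
9 | (5R,6R)-5-[4-(benzyloxy)-3,5-dimethoxyphenyl]-6-{[(tert-butyldimethylsilyl)oxy]methyl}-1,4-dioxan-2-one (trans lactone) | O=C1CO[C@H](c2cc(OC)c(OCc3ccccc3)c(OC)c2)[C@@H](CO[Si](C)(C)C(C)(C)C)O1 | intermediate
10 | tert-butyl({(5R,6R)-5-[4-(benzyloxy)-3,5-dimethoxyphenyl]-6-{[(tert-butyldimethylsilyl)oxy]methyl}-5,6-dihydro-1,4-dioxin-2-yl}oxy)dimethylsilane (O-silyl ketene acetal) | CC(C)(C)[Si](C)(C)OC1=CO[C@H](c2cc(OC)c(OCc3ccccc3)c(OC)c2)[C@@H](CO[Si](C)(C)C(C)(C)C)O1 | intermediate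
11 | methyl coumalate, methyl 2-oxo-2H-pyran-5-carboxylate | COC(=O)C1=COC(=O)C=C1 | starting material
12 | bridged lactone cycloadduct: 2-oxabicyclo[2.2.2]oct-5-en-3-one with CO2Me on C6, whose C7–C8 bond is the ring-fusion bond of the dioxane (C7, next to bridgehead C1, bears Oa and H; C8, next to bridgehead C4, bears Ob and the tert-butyldimethylsilyloxy group); Cα (R) and Cβ (R) as in 10; the four new stereocentres are not defined | COC(=O)C1=CC2C(=O)OC1C1O[C@H](c3cc(OC)c(OCc4ccccc4)c(OC)c3)[C@@H](CO[Si](C)(C)C(C)(C)C)OC21O[Si](C)(C)C(C)(C)C | intermediate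
13 | methyl (2R,3R)-3-[4-(benzyloxy)-3,5-dimethoxyphenyl]-8a-[(tert-butyldimethylsilyl)oxy]-2-{[(tert-butyldimethylsilyl)oxy]methyl}-2,3,4a,8a-tetrahydro-1,4-benzodioxine-6-carboxylate (configuration at C4a and C8a not defined) | COC(=O)C1=CC2O[C@H](c3cc(OC)c(OCc4ccccc4)c(OC)c3)[C@@H](CO[Si](C)(C)C(C)(C)C)OC2(O[Si](C)(C)C(C)(C)C)C=C1 | intermediate
14 | methyl (2R,3R)-3-[4-(benzyloxy)-3,5-dimethoxyphenyl]-2-{[(tert-butyldimethylsilyl)oxy]methyl}-2,3-dihydro-1,4-benzodioxine-6-carboxylate | COc1cc([C@H]2Oc3cc(C(=O)OC)ccc3O[C@@H]2CO[Si](C)(C)C(C)(C)C)cc(OC)c1OCc1ccccc1 | intermediate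
15 | methyl (2R,3R)-2-{[(tert-butyldimethylsilyl)oxy]methyl}-3-(4-hydroxy-3,5-dimethoxyphenyl)-2,3-dihydro-1,4-benzodioxine-6-carboxylate | COc1cc([C@H]2Oc3cc(C(=O)OC)ccc3O[C@@H]2CO[Si](C)(C)C(C)(C)C)cc(OC)c1O | intermediate
16 | methyl (2R,3R)-3-{4-[(tert-butyldimethylsilyl)oxy]-3,5-dimethoxyphenyl}-2-{[(tert-butyldimethylsilyl)oxy]methyl}-2,3-dihydro-1,4-benzodioxine-6-carboxylate | COc1cc([C@H]2Oc3cc(C(=O)OC)ccc3O[C@@H]2CO[Si](C)(C)C(C)(C)C)cc(OC)c1O[Si](C)(C)C(C)(C)C | intermediate
17 | [(2R,3R)-3-{4-[(tert-butyldimethylsilyl)oxy]-3,5-dimethoxyphenyl}-2-{[(tert-butyldimethylsilyl)oxy]methyl}-2,3-dihydro-1,4-benzodioxin-6-yl]methanol | COc1cc([C@H]2Oc3cc(CO)ccc3O[C@@H]2CO[Si](C)(C)C(C)(C)C)cc(OC)c1O[Si](C)(C)C(C)(C)C | intermediate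
18 | (2R,3R)-3-{4-[(tert-butyldimethylsilyl)oxy]-3,5-dimethoxyphenyl}-2-{[(tert-butyldimethylsilyl)oxy]methyl}-2,3-dihydro-1,4-benzodioxine-6-carbaldehyde | COc1cc([C@H]2Oc3cc(C=O)ccc3O[C@@H]2CO[Si](C)(C)C(C)(C)C)cc(OC)c1O[Si](C)(C)C(C)(C)C | intermediate
19 | 3,5-dihydroxybenzyl alcohol | OCc1cc(O)cc(O)c1 | starting material
20 | tert-butyl({3,5-bis[(tert-butyldimethylsilyl)oxy]phenyl}methoxy)dimethylsilane | CC(C)(C)[Si](C)(C)OCc1cc(O[Si](C)(C)C(C)(C)C)cc(O[Si](C)(C)C(C)(C)C)c1 | intermediate
21 | 3,5-bis[(tert-butyldimethylsilyl)oxy]benzyl bromide | BrCc1cc(O[Si](C)(C)C(C)(C)C)cc(O[Si](C)(C)C(C)(C)C)c1 | intermediate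
22 | diethyl ({3,5-bis[(tert-butyldimethylsilyl)oxy]phenyl}methyl)phosphonate | CCOP(=O)(Cc1cc(O[Si](C)(C)C(C)(C)C)cc(O[Si](C)(C)C(C)(C)C)c1)OCC | intermediate
23 | (2R,3R)-6-[(E)-2-{3,5-bis[(tert-butyldimethylsilyl)oxy]phenyl}ethenyl]-3-{4-[(tert-butyldimethylsilyl)oxy]-3,5-dimethoxyphenyl}-2-{[(tert-butyldimethylsilyl)oxy]methyl}-2,3-dihydro-1,4-benzodioxine | COc1cc([C@H]2Oc3cc(/C=C/c4cc(O[Si](C)(C)C(C)(C)C)cc(O[Si](C)(C)C(C)(C)C)c4)ccc3O[C@@H]2CO[Si](C)(C)C(C)(C)C)cc(OC)c1O[Si](C)(C)C(C)(C)C | intermediate
24 | 5-[(E)-2-[(2R,3R)-3-(4-hydroxy-3,5-dimethoxyphenyl)-2-(hydroxymethyl)-2,3-dihydro-1,4-benzodioxin-6-yl]ethenyl]benzene-1,3-diol | COc1cc([C@H]2Oc3cc(/C=C/c4cc(O)cc(O)c4)ccc3O[C@@H]2CO)cc(OC)c1O | target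

## Step count and least certain steps

Total step count: 18 (15 in the main line, 3 for phosphonate 22).
Longest linear sequence: 15 steps, from 1 to 24 (steps 1–13, 17 and 18).

**Step 9 (key step, proposed new method).**
- What may go wrong: the first C–C bond may form without the second. A stepwise Mukaiyama–Michael addition at C6, followed by silyl transfer to the pyrone-derived dienolate or by opening of the 2H-pyran, competes with collapse to the bridged lactone because the zwitterion is stabilised on both sides. Aromatisation may also proceed with departure of the ring oxygen Ob instead of the silyloxy group, which opens the dioxane. The ketene acetal may hydrolyse back to the lactone before it reacts.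
- Fallback (known chemistry), from epoxy alcohol 4 back to ester 14: purchased methyl 3,4-dihydroxybenzoate is allylated at its more acidic hydroxyl, para to the ester (allyl bromide, K2CO3, one equivalent), to give methyl 3-hydroxy-4-(prop-2-en-1-yloxy)benzoate F1. Its phenoxide (Cs2CO3, DMF) opens 4 at the benzylic carbon with inversion, which forms the Oa–Cα bond and gives methyl 3-{[(1R,2S)-1-[4-(benzyloxy)-3,5-dimethoxyphenyl]-2,3-dihydroxypropyl]oxy}-4-(prop-2-en-1-yloxy)benzoate F2. Silylation of the primary hydroxyl (TBSCl, imidazole) gives methyl 3-{[(1R,2S)-1-[4-(benzyloxy)-3,5-dimethoxyphenyl]-3-[(tert-butyldimethylsilyl)oxy]-2-hydroxypropyl]oxy}-4-(prop-2-en-1-yloxy)benzoate F3. Pd(PPh3)4 with morpholine removes the allyl group to give methyl 3-{[(1R,2S)-1-[4-(benzyloxy)-3,5-dimethoxyphenyl]-3-[(tert-butyldimethylsilyl)oxy]-2-hydroxypropyl]oxy}-4-hydroxybenzoate F4. An intramolecular Mitsunobu etherification (PPh3, DIAD) lets the phenol para to the ester displace the activated Cβ hydroxyl with inversion and closes the dioxane as 14. Ring B regiochemistry then comes from the protecting group on the catechol.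

**Step 4.**
- What may go wrong: the glycolate hydroxyl is a weak nucleophile that also chelates titanium, so the opening may be slow and isopropoxide may be transferred from titanium in its place. Partial ionisation of the benzylic C–O bond would erode the inversion at Cα. Lactonisation of the product onto the Cβ hydroxyl is harmless, since step 6 reopens the ring.
- Fallback, from 4 back to 7: the primary hydroxyl is silylated first (TBSCl, imidazole) to give tert-butyl{[(2S,3S)-3-[4-(benzyloxy)-3,5-dimethoxyphenyl]oxiran-2-yl]methoxy}dimethylsilane F5. The epoxide is then opened by 5 under catalysis by BF3·OEt2 in CH2Cl2 at −40 °C. Without a chelate, the benzylic position alone directs the borderline SN2 attack, and hydroxy ester 7 is reached directly.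

**Step 7.**
- What may go wrong: activation of the carboxyl group in place of the hindered Cβ hydroxyl would give lactonisation with retention. Elimination of the oxyphosphonium ion and participation of the electron-rich ring A on the neighbouring carbon are further risks.
- Fallback, from 7 back to 9: the Cβ hydroxyl is converted into its mesylate (MsCl, Et3N) to give propan-2-yl 2-{[(1R,2S)-1-[4-(benzyloxy)-3,5-dimethoxyphenyl]-3-[(tert-butyldimethylsilyl)oxy]-2-(methanesulfonyloxy)propyl]oxy}acetate F6. LiOH at 0 °C hydrolyses the ester to 2-{[(1R,2S)-1-[4-(benzyloxy)-3,5-dimethoxyphenyl]-3-[(tert-butyldimethylsilyl)oxy]-2-(methanesulfonyloxy)propyl]oxy}acetic acid F7. Its carboxylate displaces the mesylate on warming in DMF (6-exo-tet, inversion) to give 9. Only the hydroxyl can be activated in this sequence, so retention is excluded.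

**Step 10.**
- What may go wrong: over-reduction, in which the endocyclic benzylic Cα–Oa bond is hydrogenolysed along with the benzyl ether and the dioxane opens.
- Fallback, from 14 back to 15: Lewis-acid debenzylation with BCl3 and pentamethylbenzene as benzyl cation scavenger in CH2Cl2 at −78 °C. The two flanking methoxy groups direct boron to the benzyloxy oxygen, and no hydrogen is involved. This fallback makes no new compound (F0).

## Further compounds

F1 | step 9 | methyl 3-hydroxy-4-(prop-2-en-1-yloxy)benzoate | COC(=O)c1ccc(OCC=C)c(O)c1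
F2 | step 9 | methyl 3-{[(1R,2S)-1-[4-(benzyloxy)-3,5-dimethoxyphenyl]-2,3-dihydroxypropyl]oxy}-4-(prop-2-en-1-yloxy)benzoate | COC(=O)c1ccc(OCC=C)c(O[C@H](c2cc(OC)c(OCc3ccccc3)c(OC)c2)[C@H](CO)O)c1
F3 | step 9 | methyl 3-{[(1R,2S)-1-[4-(benzyloxy)-3,5-dimethoxyphenyl]-3-[(tert-butyldimethylsilyl)oxy]-2-hydroxypropyl]oxy}-4-(prop-2-en-1-yloxy)benzoate | COC(=O)c1ccc(OCC=C)c(O[C@H](c2cc(OC)c(OCc3ccccc3)c(OC)c2)[C@H](CO[Si](C)(C)C(C)(C)C)O)c1
F4 | step 9 | methyl 3-{[(1R,2S)-1-[4-(benzyloxy)-3,5-dimethoxyphenyl]-3-[(tert-butyldimethylsilyl)oxy]-2-hydroxypropyl]oxy}-4-hydroxybenzoate | COC(=O)c1ccc(O)c(O[C@H](c2cc(OC)c(OCc3ccccc3)c(OC)c2)[C@H](CO[Si](C)(C)C(C)(C)C)O)c1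
F5 | step 4 | tert-butyl{[(2S,3S)-3-[4-(benzyloxy)-3,5-dimethoxyphenyl]oxiran-2-yl]methoxy}dimethylsilane | CC(C)(C)[Si](C)(C)OC[C@@H]1O[C@H]1c1cc(OC)c(OCc2ccccc2)c(OC)c1
F6 | step 7 | propan-2-yl 2-{[(1R,2S)-1-[4-(benzyloxy)-3,5-dimethoxyphenyl]-3-[(tert-butyldimethylsilyl)oxy]-2-(methanesulfonyloxy)propyl]oxy}acetate | CC(C)OC(=O)CO[C@H](c1cc(OC)c(OCc2ccccc2)c(OC)c1)[C@H](CO[Si](C)(C)C(C)(C)C)OS(C)(=O)=O
F7 | step 7 | 2-{[(1R,2S)-1-[4-(benzyloxy)-3,5-dimethoxyphenyl]-3-[(tert-butyldimethylsilyl)oxy]-2-(methanesulfonyloxy)propyl]oxy}acetic acid | OC(=O)CO[C@H](c1cc(OC)c(OCc2ccccc2)c(OC)c1)[C@H](CO[Si](C)(C)C(C)(C)C)OS(C)(=O)=O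
F0 | step 10 | none | none
A1 | alternative 1 | (2R,3R)-3-(4-hydroxy-3,5-dimethoxyphenyl)-2-(hydroxymethyl)-2,3-dihydro-1,4-benzodioxine-6-carbaldehyde | COc1cc([C@H]2Oc3cc(C=O)ccc3O[C@@H]2CO)cc(OC)c1O
A2 | alternative 2 | (2R,3R)-3-[4-(benzyloxy)-3,5-dimethoxyphenyl]-2-(hydroxymethyl)-2,3-dihydro-1,4-benzodioxine-6-carbaldehyde | COc1cc([C@H]2Oc3cc(C=O)ccc3O[C@@H]2CO)cc(OC)c1OCc1ccccc1
A3 | alternative 3 | (2R,3R)-2-[(benzyloxy)methyl]-3-(4-hydroxy-3,5-dimethoxyphenyl)-2,3-dihydro-1,4-benzodioxine-6-carbaldehyde | COc1cc([C@H]2Oc3cc(C=O)ccc3O[C@@H]2COCc2ccccc2)cc(OC)c1O
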